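**Retrosynthetic overview**

1. The target is read as methyl (13R)-18-acetoxylabd-8(17)-en-15-oate. C17 is added last by Wittig methylenation of a C8 ketone, and C9 is set by equilibration next to that ketone.
2. Key disconnection: ring B is closed at C7–C8 by the aldol half of an iron-hydride MHAT radical–polar crossover annulation whose radical half first joins C10 to C9. The partners are a ring A aldehyde (C7 aldehyde on the C5 side chain, C1=C10 alkene) and (R)-6-methylcyclohept-2-enone.
3. Enabling feature: in ring B, C10 and C7 are linked through C5–C6 while C8 and C9 are neighbours, and the side chain C11–C15 ends in the carboxyl carbon C15, six bonds from C8. C8, C9 and the whole side chain can therefore be carried as a seven-membered enone (temporary ring C, C15 as ring ketone); later scission of C8–C15 releases the C8 ketone and the C15 ester.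
4. Ring order: ring A (asymmetric Michael/Robinson annulation sets C4; CBS reduction and Johnson–Claisen relay it to C5), temporary ring C (RCM from (R)-citronellal, which brings C13), ring B (key step), then ring C is opened.
5. Stereoconvergence: the key step only has to control the face of C10. Every C7/C8/C9 isomer it gives funnels into one 8-ketone.

Key step: step 10

Remark: atoms carry labdane numbers (C1–C10 decalin, C11–C16 side chain, C17 exocyclic CH2, C18 the oxygenated CH2 on C4, C19/C20 the methyls on C4/C10); α/β refer to the usual drawing with the C20 methyl β, and ξ marks a centre present as a mixture.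

**Step 1**
Reactants: 1 ethyl 2-methyl-3-oxopropanoate; 2 pent-1-en-3-one
Product: 4 ethyl (1R)-1,3-dimethyl-4-oxocyclohex-2-ene-1-carboxylate, via Michael adduct 3 (not isolated)
Conditions: 6′-hydroxy cinchona alkaloid catalyst (9-O-(9-phenanthryl)cupreidine or its cupreine pseudo-enantiomer, whichever delivers the R adduct, 10 mol %), CH2Cl2, −20 °C; then pyrrolidine (20 mol %), AcOH, toluene, 80 °C
Reagents that add atoms: none
Why: The bifunctional cinchona base should deliver the 1,3-dicarbonyl donor to one face of the enone in an asymmetric Michael addition that creates the quaternary C4, and amine/acid then drives the Robinson-type aldol condensation of the ethyl-ketone α-carbon onto the non-enolisable aldehyde, the only six-membered closure open to 3.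

**Step 2**
Reactants: 4 ethyl (1R)-1,3-dimethyl-4-oxocyclohex-2-ene-1-carboxylate
Product: 5 ethyl (1R,4R)-4-hydroxy-1,3-dimethylcyclohex-2-ene-1-carboxylate
Conditions: (S)-2-methyl-CBS-oxazaborolidine (15 mol %), BH3·SMe2, THF, −20 °C; MeOH quench
Reagents that add atoms: none
Why: Corey–Bakshi–Shibata reduction is reagent-controlled for 2-substituted cyclohexenones (the alkenyl side acts as the large group), so the carbinol centre (future C1, oxygen cis to the C4 methyl) should be set independently of the remote C4 centre while the ester stays untouched.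

**Step 3**
Reactants: 5 ethyl (1R,4R)-4-hydroxy-1,3-dimethylcyclohex-2-ene-1-carboxylate
Product: 6 (1R,4R)-4-(hydroxymethyl)-2,4-dimethylcyclohex-2-en-1-ol
Conditions: LiAlH4, THF, 0 °C → rt; H2O/NaOH work-up
Reagents that add atoms: none
Why: LiAlH4 reduction of the neopentyl ester to the primary alcohol (future C18) is standard and leaves the allylic alcohol and the trisubstituted alkene alone.

**Step 4**
Reactants: 6 (1R,4R)-4-(hydroxymethyl)-2,4-dimethylcyclohex-2-en-1-ol
Product: 7 (1R,4R)-4-{[(tert-butyldimethylsilyl)oxy]methyl}-2,4-dimethylcyclohex-2-en-1-ol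
Conditions: TBSCl (1.05 equiv), imidazole, CH2Cl2, 0 °C
Reagents that add atoms: tert-butyl(chloro)dimethylsilane, CC(C)(C)[Si](C)(C)Cl
Why: Silylation with TBSCl/imidazole should select the primary over the secondary allylic hydroxyl, which keeps the carbinol free for the rearrangement.

**Step 5**
Reactants: 7 (1R,4R)-4-{[(tert-butyldimethylsilyl)oxy]methyl}-2,4-dimethylcyclohex-2-en-1-ol
Product: 9 ethyl 2-[(1R,6R)-6-{[(tert-butyldimethylsilyl)oxy]methyl}-2,6-dimethylcyclohex-2-en-1-yl]acetate, via ketene acetal 8 (not isolated)
Conditions: MeC(OEt)3 (6 equiv), EtCO2H (cat.), xylene, 140 °C, EtOH distilled off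
Reagents that add atoms: triethyl orthoacetate, CCOC(C)(OCC)OCC
Why: In the Johnson–Claisen rearrangement the ketene acetal rearranges suprafacially across the cyclohexene, so the new C5–C6 bond should form on the face that carried the C–O bond (1,3-chirality transfer), cis to the C4 methyl and anti to the pseudoaxial CH2OTBS, while the alkene moves to C1=C10.

**Step 6**
Reactants: 9 ethyl 2-[(1R,6R)-6-{[(tert-butyldimethylsilyl)oxy]methyl}-2,6-dimethylcyclohex-2-en-1-yl]acetate
Product: 10 2-[(1R,6R)-6-{[(tert-butyldimethylsilyl)oxy]methyl}-2,6-dimethylcyclohex-2-en-1-yl]acetaldehyde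
Conditions: DIBAL-H (1.1 equiv), CH2Cl2, −78 °C; Rochelle salt
Reagents that add atoms: none
Why: Partial ester reduction with DIBAL-H at −78 °C stops at the aldehyde (C7) through the stable tetrahedral aluminate, and the silyl ether and alkene are inert.

**Step 7**
Reactants: 11 (R)-citronellal
Product: 12 (5R)-5,9-dimethyldeca-1,8-dien-3-ol (3ξ)
Conditions: CH2=CHMgBr, THF, −78 → 0 °C; aq. NH4Cl
Reagents that add atoms: vinylmagnesium bromide, C=C[Mg]Br
Why: Grignard 1,2-addition to the aldehyde installs the vinyl carbinol; the new carbinol centre is oxidised away in step 9, so its configuration does not matter.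

**Step 8**
Reactants: 12 (5R)-5,9-dimethyldeca-1,8-dien-3-ol
Product: 13 (6R)-6-methylcyclohept-2-en-1-ol (1ξ)
Conditions: second-generation Grubbs catalyst (3 mol %), CH2Cl2 (0.01 M), 40 °C
Reagents that add atoms: none
Why: Ring-closing metathesis should initiate at the vinyl carbinol and close the seven-membered ring on the trisubstituted alkene with loss of 2-methylpropene.

**Step 9**
Reactants: 13 (6R)-6-methylcyclohept-2-en-1-ol
Product: 14 (R)-6-methylcyclohept-2-en-1-one
Conditions: Dess–Martin periodinane, NaHCO3, CH2Cl2, rt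
Reagents that add atoms: none
Why: Dess–Martin oxidation of the allylic alcohol gives the enone (C15 ketone, C8=C9 alkene), and the methyl-bearing centre (C13) is not enolisable and cannot be eroded.

**Step 10**
Reactants: 10 2-[(1R,6R)-6-{[(tert-butyldimethylsilyl)oxy]methyl}-2,6-dimethylcyclohex-2-en-1-yl]acetaldehyde; 14 (R)-6-methylcyclohept-2-en-1-one
Product: 17 18-[(tert-butyldimethylsilyl)oxy]-7ξ-hydroxy-17-nor-8,15-cyclolabdan-15-one (5α-H; 10β-methyl; 13R; 8ξ,9ξ), via tertiary radical 15 (not isolated), via iron enolate 16 (not isolated)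
Conditions: Fe(acac)3 (30 mol %), PhSiH3 (2.5 equiv), 14 (2 equiv), EtOH/(CH2OH)2 5:1, degassed, 0 °C → rt
Reagents that add atoms: none
Why: Fe(acac)3 and PhSiH3 form an iron hydride that transfers a hydrogen atom to C1 of the C1=C10 alkene (Markovnikov MHAT); the tertiary C10 radical 15 adds to the β-carbon C9 of enone 14 (Giese addition), divalent iron reduces the resulting α-keto radical to the trivalent iron enolate 16, and C8 of this enolate closes ring B on the C7 aldehyde by an intramolecular aldol addition (6-(enolexo)-exo-trig, chair transition state). The closest known reaction type is the MHAT-initiated radical–polar crossover (Giese/aldol) annulation of an aldehyde-tethered alkene with a cyclic enone, an extension of the Fe(acac)3/PhSiH3 reductive olefin–enone coupling. The one selectivity that must be right is the face of the C10 radical: C9 is expected to enter on the α-face, anti to the C5 side chain and to the syn-axial C19 methyl on C4, which sets the quaternary C10 (C20 β) and thereby the trans A/B fusion with the existing C5 centre. The centres formed at C7, C8 and C9 need no control, because C7 and C8 lose their stereogenicity in steps 11–13 and C9 is equilibrated next to the C8 ketone in step 14, so all diastereomers of 17 converge. Chemoselectivity rests on the preference of the iron hydride for the electron-rich trisubstituted alkene over the enone and on the six-membered aldol closure outrunning protonation of 16.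

**Step 11**
Reactants: 17 18-[(tert-butyldimethylsilyl)oxy]-7ξ-hydroxy-17-nor-8,15-cyclolabdan-15-one
Product: 19 18-[(tert-butyldimethylsilyl)oxy]-17-nor-8,15-cyclolabd-7-en-15-one (9ξ), via mesylate 18 (not isolated)
Conditions: MsCl, Et3N, CH2Cl2, 0 °C; then DBU, rt
Reagents that add atoms: none
Why: Mesylation followed by E1cB elimination of the β-mesyloxy ketone (aldol dehydration) should remove the C7 oxygen and the C8 stereocentre in one operation and give the conjugated enone.

**Step 12**
Reactants: 19 18-[(tert-butyldimethylsilyl)oxy]-17-nor-8,15-cyclolabd-7-en-15-one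
Product: 20 18-[(tert-butyldimethylsilyl)oxy]-15-(triethylsilyloxy)-17-nor-8,15-cyclolabd-8(15)-ene (9ξ)
Conditions: Et3SiH (1.5 equiv), RhCl(PPh3)3 (2 mol %), toluene, 60 °C
Reagents that add atoms: triethylsilane, CC[SiH](CC)CC
Why: RhCl(PPh3)3-catalysed 1,4-hydrosilylation of the s-cis enone with a monohydrosilane should place hydrogen on C7 and give the silyl enol ether regiospecifically at C8=C15.

**Step 13**
Reactants: 20 18-[(tert-butyldimethylsilyl)oxy]-15-(triethylsilyloxy)-17-nor-8,15-cyclolabd-8(15)-ene
Product: 22 (13R)-18-[(tert-butyldimethylsilyl)oxy]-8-oxo-17-norlabdan-15-oic acid (9ξ), via silyl ester 21 (not isolated)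
Conditions: O3, CH2Cl2, −78 °C; Me2S, −78 °C → rt; aq. work-up
Reagents that add atoms: ozone, [O-][O+]=O
Why: Ozonolysis of the electron-rich silyl enol ether, the only C=C bond in the molecule, should cleave C8=C15 and open the temporary ring to the C8 ketone and the C15 silyl ester, which hydrolyses on work-up.

**Step 14**
Reactants: 22 (13R)-18-[(tert-butyldimethylsilyl)oxy]-8-oxo-17-norlabdan-15-oic acid
Product: 23 methyl (13R)-18-hydroxy-8-oxo-17-norlabdan-15-oate (9α-H)
Conditions: HCl (1.25 M in MeOH), 50 °C
Reagents that add atoms: methanol, CO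
Why: Methanolic HCl should effect Fischer esterification at C15, cleave the primary TBS ether and equilibrate C9 through the enol of the C8 ketone, so that the C9 epimers converge under thermodynamic control on the isomer with the side chain equatorial on the trans-decalin.

**Step 15**
Reactants: 23 methyl (13R)-18-hydroxy-8-oxo-17-norlabdan-15-oate
Product: 24 methyl (13R)-18-hydroxylabd-8(17)-en-15-oate
Conditions: Ph3PCH3Br (4 equiv), KOtBu (4 equiv), toluene, rt → 80 °C
Reagents that add atoms: methyltriphenylphosphonium bromide, C[P+](c1ccccc1)(c1ccccc1)c1ccccc1.[Br-]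
Why: Wittig methylenation of the hindered C8 ketone with excess ylide installs C17, and the basic medium cannot erode C9 because that centre already sits in its thermodynamic configuration.

**Step 16**
Reactants: 24 methyl (13R)-18-hydroxylabd-8(17)-en-15-oate
Product: 25 methyl (13R)-18-acetoxylabd-8(17)-en-15-oate
Conditions: Ac2O, pyridine, DMAP (cat.), CH2Cl2, rt
Reagents that add atoms: acetic anhydride, CC(=O)OC(C)=O
Why: DMAP-catalysed acetylation of the neopentyl primary alcohol should give the target, and nothing else in the molecule reacts.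

**Compound list**

1 | ethyl 2-methyl-3-oxopropanoate | CCOC(=O)C(C)C=O | starting material
2 | pent-1-en-3-one | CCC(=O)C=C | starting material
3 | ethyl (2R)-2-formyl-2-methyl-5-oxoheptanoate | CCOC(=O)[C@@](C)(C=O)CCC(=O)CC | intermediate
4 | ethyl (1R)-1,3-dimethyl-4-oxocyclohex-2-ene-1-carboxylate | O=C1CC[C@@](C)(C(=O)OCC)C=C1C | intermediate
5 | ethyl (1R,4R)-4-hydroxy-1,3-dimethylcyclohex-2-ene-1-carboxylate | O[C@@H]1CC[C@@](C)(C(=O)OCC)C=C1C | intermediate
6 | (1R,4R)-4-(hydroxymethyl)-2,4-dimethylcyclohex-2-en-1-ol | O[C@@H]1CC[C@@](C)(CO)C=C1C | intermediate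
7 | (1R,4R)-4-{[(tert-butyldimethylsilyl)oxy]methyl}-2,4-dimethylcyclohex-2-en-1-ol | O[C@@H]1CC[C@@](C)(CO[Si](C)(C)C(C)(C)C)C=C1C | intermediate
8 | 1-ethoxyvinyl ether of 7 (mixed ketene acetal) | C=C(OCC)O[C@@H]1CC[C@@](C)(CO[Si](C)(C)C(C)(C)C)C=C1C | intermediate
9 | ethyl 2-[(1R,6R)-6-{[(tert-butyldimethylsilyl)oxy]methyl}-2,6-dimethylcyclohex-2-en-1-yl]acetate | CCOC(=O)C[C@H]1[C@](C)(CO[Si](C)(C)C(C)(C)C)CCC=C1C | intermediate
10 | 2-[(1R,6R)-6-{[(tert-butyldimethylsilyl)oxy]methyl}-2,6-dimethylcyclohex-2-en-1-yl]acetaldehyde | O=CC[C@H]1[C@](C)(CO[Si](C)(C)C(C)(C)C)CCC=C1C | intermediate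
11 | (R)-citronellal | CC(C)=CCC[C@@H](C)CC=O | starting material
12 | (5R)-5,9-dimethyldeca-1,8-dien-3-ol (3ξ) | CC(C)=CCC[C@@H](C)CC(O)C=C | intermediate
13 | (6R)-6-methylcyclohept-2-en-1-ol (1ξ) | OC1C=CCC[C@@H](C)C1 | intermediate
14 | (R)-6-methylcyclohept-2-en-1-one | O=C1C=CCC[C@@H](C)C1 | intermediate
15 | C10 tertiary radical formed from 10 by hydrogen atom transfer to C1 | O=CC[C@H]1[C@](C)(CO[Si](C)(C)C(C)(C)C)CCC[C]1C | intermediate
16 | trivalent iron enolate of the C9–C10 Giese adduct (drawn as the free enolate anion; 9ξ) | O=CC[C@H]1[C@](C)(CO[Si](C)(C)C(C)(C)C)CCC[C@]1(C)C2CC[C@@H](C)CC([O-])=C2 | intermediate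
17 | 18-[(tert-butyldimethylsilyl)oxy]-7ξ-hydroxy-17-nor-8,15-cyclolabdan-15-one (trans A/B, 5α-H, 10β-methyl, 4α-CH2OTBS, 13R; 8ξ,9ξ) | O=C1C[C@H](C)CCC2C1C(O)C[C@H]3[C@](C)(CO[Si](C)(C)C(C)(C)C)CCC[C@]23C | intermediate
18 | 7-O-methanesulfonate of 17 | O=C1C[C@H](C)CCC2C1C(OS(C)(=O)=O)C[C@H]3[C@](C)(CO[Si](C)(C)C(C)(C)C)CCC[C@]23C | intermediate
19 | 18-[(tert-butyldimethylsilyl)oxy]-17-nor-8,15-cyclolabd-7-en-15-one (9ξ) | O=C1C[C@H](C)CCC2C1=CC[C@H]3[C@](C)(CO[Si](C)(C)C(C)(C)C)CCC[C@]23C | intermediate
20 | 18-[(tert-butyldimethylsilyl)oxy]-15-(triethylsilyloxy)-17-nor-8,15-cyclolabd-8(15)-ene (9ξ) | CC[Si](CC)(CC)OC1=C2CC[C@H]3[C@](C)(CO[Si](C)(C)C(C)(C)C)CCC[C@]3(C)C2CC[C@@H](C)C1 | intermediate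
21 | triethylsilyl (13R)-18-[(tert-butyldimethylsilyl)oxy]-8-oxo-17-norlabdan-15-oate (9ξ) | O=C1CC[C@H]2[C@](C)(CO[Si](C)(C)C(C)(C)C)CCC[C@]2(C)C1CC[C@@H](C)CC(=O)O[Si](CC)(CC)CC | intermediate
22 | (13R)-18-[(tert-butyldimethylsilyl)oxy]-8-oxo-17-norlabdan-15-oic acid (9ξ) | O=C1CC[C@H]2[C@](C)(CO[Si](C)(C)C(C)(C)C)CCC[C@]2(C)C1CC[C@@H](C)CC(=O)O | intermediate
23 | methyl (13R)-18-hydroxy-8-oxo-17-norlabdan-15-oate (9α-H, side chain equatorial) | O=C1CC[C@H]2[C@](C)(CO)CCC[C@]2(C)[C@H]1CC[C@@H](C)CC(=O)OC | intermediate
24 | methyl (13R)-18-hydroxylabd-8(17)-en-15-oate | C=C1CC[C@H]2[C@](C)(CO)CCC[C@]2(C)[C@H]1CC[C@@H](C)CC(=O)OC | intermediate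
25 | methyl (13R)-18-acetoxylabd-8(17)-en-15-oate, (4R,5R,9S,10R,13R) | C=C1CC[C@H]2[C@](C)(COC(C)=O)CCC[C@]2(C)[C@H]1CC[C@@H](C)CC(=O)OC | target

**Step count**

Total step count: 16. Longest linear sequence: 13 steps (steps 1–6 and 10–16); the enone branch (steps 7–9) joins at step 10.

**Steps most likely to fail**

Step 10. Hydrogen transfer to the C10 radical before it reaches the enone, or protonation of enolate 16 before it reaches the aldehyde, would leave ring B open; attack on the β-face of C10 would lead into the cis-fused series. The fallback sets out from 10 (together with 14) and comes back at 19, and it separates fragment union from ring closure. Aldehyde 10 is masked with HC(OMe)3/PPTS in MeOH as the dimethyl acetal of 10 F1. F1 and 14 are joined by the plain Fe(acac)3/PhSiH3 reductive olefin–enone coupling, a radical conjugate addition that ends in protonation, to give the keto acetal F2. PPTS in wet acetone then frees the aldehyde, and pyrrolidine/AcOH closes ring B by aldol condensation of C8 onto C7, which gives 19 directly. If the C10 face is the weak point, the cis- and trans-fused isomers are separated at the stage of F2.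

Step 1. The largely enolised formyl ester may add with insufficient facial discrimination, which would mean a low enantiomeric excess at C4, a centre that nothing later can correct. The fallback sets out from 1 (together with 2) and comes back at 4, and it replaces catalyst control by auxiliary control. 1 is condensed with (R)-1-phenylethylamine (or its enantiomer, as the sense of induction requires) to the secondary enamino ester ethyl (Z)-2-methyl-3-{[(1R)-1-phenylethyl]amino}prop-2-enoate F3. F3 adds to 2 through a chair-like aza-ene transition state to give the imine of the Michael adduct F4. Aqueous AcOH hydrolyses F4 to 3, and the pyrrolidine/AcOH cyclisation of step 1 then leads to 4.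

Step 14. The equilibrium at C9 may not lie far enough on the side of the 9α-H epimer, or enolisation towards the hindered C9 may be too slow. The fallback sets out from 23 (as the epimer mixture) and comes back at 23, and it replaces thermodynamic by kinetic control. 23 is converted with TMSCl/NaI/Et3N in MeCN (equilibrating conditions) into the more substituted silyl enol ether, methyl (13R)-8,18-bis(trimethylsilyloxy)-17-norlabd-8-en-15-oate F5. TBAF at −78 °C in the presence of 2,6-di-tert-butyl-4-methylphenol releases the C8=C9 enolate, which should be protonated axially on the α-face, anti to the C20 methyl, and give 23 as the 9α-H epimer; the C18 silyl ether is cleaved in the same operation.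

**Further compounds**

F1 | step 10 | dimethyl acetal of 10, tert-butyl{[(1R,2R)-2-(2,2-dimethoxyethyl)-1,3-dimethylcyclohex-3-en-1-yl]methoxy}dimethylsilane | COC(OC)C[C@H]1[C@](C)(CO[Si](C)(C)C(C)(C)C)CCC=C1C
F2 | step 10 | keto acetal from reductive coupling of F1 with 14 (C9–C10 bond formed, ring B open, 9ξ) | COC(OC)C[C@H]1[C@](C)(CO[Si](C)(C)C(C)(C)C)CCC[C@]1(C)C2CC[C@@H](C)CC(=O)C2
F3 | step 1 | ethyl (Z)-2-methyl-3-{[(1R)-1-phenylethyl]amino}prop-2-enoate | CCOC(=O)/C(C)=C\N[C@H](C)c1ccccc1
F4 | step 1 | N-[(1R)-1-phenylethyl] imine of Michael adduct 3 | CCOC(=O)[C@@](C)(/C=N/[C@H](C)c1ccccc1)CCC(=O)CC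
F5 | step 14 | methyl (13R)-8,18-bis(trimethylsilyloxy)-17-norlabd-8-en-15-oate | COC(=O)C[C@H](C)CCC1=C(O[Si](C)(C)C)CC[C@H]2[C@](C)(CO[Si](C)(C)C)CCC[C@]12C
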